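The dihydrofuran ring (benzofuran numbering) is built by a [3+2] construction from two pieces that carry neither the ring nor its ether bond. The C3 methylene enters as a benzylic zinc reagent on a fluoroacetophenone, and O1–C2 as the carbonyl group of methacrolein. In one operation, catalyst-controlled addition forms C3–C2 and sets C2, and the new alkoxide then displaces fluoride at C7a to form O1–C7a. The step exploits the fact that C7a lies para to the C5 ketone of the target, which activates this carbon for substitution. Hydration of the isopropenyl group and an asymmetric Mukaiyama aldol reaction with 2,2-dimethylchroman-6-carbaldehyde complete the molecule.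

Key step: step 3

Remark: the sense of induction of the two chiral catalysts (steps 3 and 6) is assigned by analogy with their closest known cases; should a first run show the opposite sense, the mirror-image ligand is used.

Step 1
Reactants: 1 1-(4-fluoro-2-hydroxyphenyl)ethan-1-one
Product: 2 1-[5-(chloromethyl)-4-fluoro-2-hydroxyphenyl]ethan-1-one
Conditions: (CH2O)n, conc. HCl, 40 °C
Reagents that add atoms: formaldehyde (as paraformaldehyde), C=O; hydrogen chloride, Cl
Why: Blanc chloromethylation (electrophilic aromatic substitution) should go para to the hydroxyl group, at the carbon that is also ortho to fluorine and meta to the acetyl group, because the other activated position is flanked by OH and F.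

Step 2
Reactants: 2 1-[5-(chloromethyl)-4-fluoro-2-hydroxyphenyl]ethan-1-one
Product: 3 1-{2-[(tert-butyldimethylsilyl)oxy]-5-(chloromethyl)-4-fluorophenyl}ethan-1-one
Conditions: TBSOTf (1.1 equiv), 2,6-lutidine, CH2Cl2, −78 → 0 °C
Reagents that add atoms: tert-butyldimethylsilyl trifluoromethanesulfonate (TBSOTf), CC(C)(C)[Si](C)(C)OS(=O)(=O)C(F)(F)F
Why: O-silylation with a silyl triflate and a hindered, weakly basic pyridine should cap the phenol without forming the free phenoxide that would expel chloride to a para-quinone methide, and it removes the acidic proton before the organozinc step.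

Step 3
Reactants: 3 1-{2-[(tert-butyldimethylsilyl)oxy]-5-(chloromethyl)-4-fluorophenyl}ethan-1-one; 4 methacrolein
Product: 7 1-[(2S)-6-hydroxy-2-(prop-1-en-2-yl)-2,3-dihydro-1-benzofuran-5-yl]ethan-1-one, via benzylic zinc chloride 5 (not isolated), via chlorozinc alkoxide 6 (not isolated)
Conditions: Zn dust, LiCl, THF, 25 °C; then 4, Ti(OiPr)4 (1.5 equiv), (1R,2R)-1,2-bis(trifluoromethanesulfonamido)cyclohexane (10 mol %), toluene, −30 °C; then KOt-Bu (3.5 equiv), DMPU, 0 → 45 °C; aq. NH4Cl
Reagents that add atoms: none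
Why: Proposed new method: zinc inserts into the benzylic C–Cl bond of 3 to give 5, whose benzyl group is passed to titanium and added 1,2 to methacrolein inside the chiral bis(sulfonamide)–titanium complex, forming C3–C2; tert-butoxide then frees the alkoxide of 6, which attacks C7a and expels fluoride through a Meisenheimer intermediate, forming O1–C7a, and the excess alkoxide also cleaves the aryl silyl ether. The closest known reaction types are the Ti(OiPr)4/chiral bis(sulfonamide)-catalysed enantioselective addition of functionalised dialkylzincs to aldehydes including enals, the uncatalysed addition of LiCl-derived benzylic zinc chlorides to aldehydes, and the base-induced SNAr etherification of 2-(2-fluoroaryl)ethanols; enantioselective transfer of a benzyl group from a benzylic zinc halide has not been shown. The dihydrofuran ring closes 5-exo-trig by addition–elimination at an aromatic carbon. C2 is the only new stereocentre and is set by the catalyst: the (1R,2R)-ligand is expected, by analogy with its Si-face delivery of alkyl groups to aldehydes, to give the (S)-alkoxide, and the substitution step does not touch this centre. The step needs aldehyde-over-ketone chemoselectivity, which the low reactivity of organozinc and organotitanium species toward the aryl ketone should secure, and a fast ring closure, which the acetyl group para to fluorine provides; no second oxygen nucleophile is present, so only the five-membered ether can form. The racemic background addition is to be held back by the low temperature and the toluene medium.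

Step 4
Reactants: 7 1-[(2S)-6-hydroxy-2-(prop-1-en-2-yl)-2,3-dihydro-1-benzofuran-5-yl]ethan-1-one
Product: 8 1-[(2S)-6-hydroxy-2-(2-hydroxypropan-2-yl)-2,3-dihydro-1-benzofuran-5-yl]ethan-1-one
Conditions: Co(acac)2 (20 mol %), PhSiH3, O2 (1 atm), THF, 25 °C; then aq. Na2S2O3
Reagents that add atoms: dioxygen, O=O
Why: Mukaiyama hydration (hydrogen-atom transfer to the 1,1-disubstituted alkene, trapping of the tertiary radical by O2, reduction of the peroxide) should give the Markovnikov tertiary alcohol under neutral conditions that leave the ketone, the phenol and the C2 stereocentre untouched.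

Step 5
Reactants: 8 1-[(2S)-6-hydroxy-2-(2-hydroxypropan-2-yl)-2,3-dihydro-1-benzofuran-5-yl]ethan-1-one
Product: 9 (2S)-6-[(trimethylsilyl)oxy]-2-{2-[(trimethylsilyl)oxy]propan-2-yl}-5-{1-[(trimethylsilyl)oxy]ethenyl}-2,3-dihydro-1-benzofuran
Conditions: TMSOTf (3.6 equiv), Et3N, CH2Cl2, 0 °C; pentane extraction, used crude
Reagents that add atoms: trimethylsilyl trifluoromethanesulfonate (TMSOTf), C[Si](C)(C)OS(=O)(=O)C(F)(F)F
Why: Soft enolisation with a silyl triflate and a tertiary amine should convert the methyl ketone into its silyl enol ether and silylate both hydroxyl groups, so that the aldol step meets no free OH.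

Step 6
Reactants: 9 (2S)-6-[(trimethylsilyl)oxy]-2-{2-[(trimethylsilyl)oxy]propan-2-yl}-5-{1-[(trimethylsilyl)oxy]ethenyl}-2,3-dihydro-1-benzofuran; 10 2,2-dimethyl-3,4-dihydro-2H-chromene-6-carbaldehyde
Product: 12 (3S)-3-(2,2-dimethyl-3,4-dihydro-2H-chromen-6-yl)-3-hydroxy-1-[(2S)-6-hydroxy-2-(2-hydroxypropan-2-yl)-2,3-dihydro-1-benzofuran-5-yl]propan-1-one, via silyl-protected aldol adduct 11 (not isolated)
Conditions: SiCl4 (1.5 equiv), chiral binaphthyldiamine-derived bisphosphoramide (5 mol %, enantiomer for Si-face attack), i-Pr2NEt (10 mol %), CH2Cl2, −78 °C; aq. KF/NaHCO3; then TBAF, AcOH, THF, 0 °C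
Reagents that add atoms: none
Why: In this catalytic asymmetric Mukaiyama aldol addition (Lewis-base-activated SiCl4), the bisphosphoramide-bound silicon cation should activate aldehyde 10 and direct the enol ether to its Si face, setting the carbinol centre as (S) by catalyst control independent of the remote C2 centre, and buffered fluoride then removes the remaining silyl ether under conditions too mild for retro-aldol cleavage or dehydration.

Compound list
1 | 1-(4-fluoro-2-hydroxyphenyl)ethan-1-one | CC(=O)c1ccc(F)cc1O | starting material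
2 | 1-[5-(chloromethyl)-4-fluoro-2-hydroxyphenyl]ethan-1-one | CC(=O)c1cc(CCl)c(F)cc1O | intermediate
3 | 1-{2-[(tert-butyldimethylsilyl)oxy]-5-(chloromethyl)-4-fluorophenyl}ethan-1-one | CC(=O)c1cc(CCl)c(F)cc1O[Si](C)(C)C(C)(C)C | intermediate
4 | methacrolein (2-methylprop-2-enal) | CC(=C)C=O | starting material
5 | {5-acetyl-4-[(tert-butyldimethylsilyl)oxy]-2-fluorobenzyl}zinc chloride | CC(=O)c1cc(C[Zn]Cl)c(F)cc1O[Si](C)(C)C(C)(C)C | intermediate (not isolated)
6 | metal alkoxide of 1-{2-[(tert-butyldimethylsilyl)oxy]-4-fluoro-5-[(2S)-2-hydroxy-3-methylbut-3-en-1-yl]phenyl}ethan-1-one, drawn as the chlorozinc alkoxide | CC(=O)c1cc(C[C@H](O[Zn]Cl)C(C)=C)c(F)cc1O[Si](C)(C)C(C)(C)C | intermediate (not isolated)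
7 | 1-[(2S)-6-hydroxy-2-(prop-1-en-2-yl)-2,3-dihydro-1-benzofuran-5-yl]ethan-1-one | CC(=O)c1cc2c(cc1O)O[C@H](C(C)=C)C2 | intermediate
8 | 1-[(2S)-6-hydroxy-2-(2-hydroxypropan-2-yl)-2,3-dihydro-1-benzofuran-5-yl]ethan-1-one | CC(=O)c1cc2c(cc1O)O[C@H](C(C)(C)O)C2 | intermediate
9 | (2S)-6-[(trimethylsilyl)oxy]-2-{2-[(trimethylsilyl)oxy]propan-2-yl}-5-{1-[(trimethylsilyl)oxy]ethenyl}-2,3-dihydro-1-benzofuran | C=C(O[Si](C)(C)C)c1cc2c(cc1O[Si](C)(C)C)O[C@H](C(C)(C)O[Si](C)(C)C)C2 | intermediate
10 | 2,2-dimethyl-3,4-dihydro-2H-chromene-6-carbaldehyde | CC1(C)CCc2cc(C=O)ccc2O1 | starting material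
11 | (3S)-3-(2,2-dimethyl-3,4-dihydro-2H-chromen-6-yl)-3-hydroxy-1-[(2S)-6-hydroxy-2-{2-[(trimethylsilyl)oxy]propan-2-yl}-2,3-dihydro-1-benzofuran-5-yl]propan-1-one | CC1(C)CCc2cc([C@@H](O)CC(=O)c3cc4c(cc3O)O[C@H](C(C)(C)O[Si](C)(C)C)C4)ccc2O1 | intermediate (not isolated)
12 | (3S)-3-(2,2-dimethyl-3,4-dihydro-2H-chromen-6-yl)-3-hydroxy-1-[(2S)-6-hydroxy-2-(2-hydroxypropan-2-yl)-2,3-dihydro-1-benzofuran-5-yl]propan-1-one | CC1(C)CCc2cc([C@@H](O)CC(=O)c3cc4c(cc3O)O[C@H](C(C)(C)O)C4)ccc2O1 | target

Total step count: 6. Longest linear sequence: 6 steps (1 → 2 → 3 → 7 → 8 → 9 → 12).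

Steps most likely to fail

Step 3 (proposed new method). The uncatalysed, racemic benzyl transfer from zinc may outrun the titanium-bound pathway in the salt-rich medium, so that facial selectivity is poor. In addition, enolisation of the acetyl group by the alkoxide may slow the ring closure. The fallback uses known chemistry, sets out from 3 and returns at 7. Zinc insertion into 3 as before and uncatalysed addition of the benzylic zinc chloride to 4, followed by aqueous work-up, give the racemic allylic alcohol 1-{2-[(tert-butyldimethylsilyl)oxy]-4-fluoro-5-(2-hydroxy-3-methylbut-3-en-1-yl)phenyl}ethan-1-one F1. Sharpless kinetic resolution (Ti(OiPr)4, D-(−)-diisopropyl tartrate, t-BuOOH, 4 Å sieves, CH2Cl2, −20 °C) should leave the (S)-allylic alcohol F2 and convert the (R)-enantiomer into the (R,R)-epoxy alcohol F3. Alcohol F2 is then closed to 7 with KOt-Bu in DMPU. At most half of the material is carried on, and the two ring bonds are then formed in separate operations.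

Step 6. Facial selectivity may be insufficient with this hindered ortho-silyloxy aryl enol ether, and the electron-rich benzylic aldolate may ionise or dehydrate under the Lewis acid. The fallback sets out from 8 and returns at 12. Claisen–Schmidt condensation of 8 with 10 (KOH, EtOH) gives the 2′-hydroxychalcone F4. Silylation of the phenol (TBSCl, imidazole, DMF) gives the silyl-protected chalcone F5. Enantioselective conjugate borylation (CuCl, NaOt-Bu, a Josiphos-type ferrocenyl diphosphine, B2pin2, MeOH, THF) gives the β-boryl ketone F6. Oxidation in the same flask with NaBO3 proceeds with retention and gives the silyl-protected β-hydroxy ketone F7. TBAF/AcOH then releases 12.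

Step 1. The chloromethylation may over-alkylate to diarylmethanes, and the para-hydroxybenzyl chloride may self-condense during the reaction or on the way to step 2. The fallback sets out from 1 and returns at 3, without ever handling the free hydroxybenzyl chloride. Bromination para to the hydroxyl group (NBS, MeCN) gives 1-(5-bromo-4-fluoro-2-hydroxyphenyl)ethan-1-one F8. Silylation (TBSCl, imidazole) gives the silyl ether F9. Stille coupling with tributyl(hydroxymethyl)stannane (Pd(PPh3)4, zerovalent palladium, dioxane, 90 °C) gives the benzylic alcohol F10. MsCl/Et3N followed by LiCl then gives 3.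

Further compounds
F1 | step 3 | racemic 1-{2-[(tert-butyldimethylsilyl)oxy]-4-fluoro-5-(2-hydroxy-3-methylbut-3-en-1-yl)phenyl}ethan-1-one | CC(=O)c1cc(CC(O)C(C)=C)c(F)cc1O[Si](C)(C)C(C)(C)C
F2 | step 3 | 1-{2-[(tert-butyldimethylsilyl)oxy]-4-fluoro-5-[(2S)-2-hydroxy-3-methylbut-3-en-1-yl]phenyl}ethan-1-one | CC(=O)c1cc(C[C@H](O)C(C)=C)c(F)cc1O[Si](C)(C)C(C)(C)C
F3 | step 3 | 1-{2-[(tert-butyldimethylsilyl)oxy]-4-fluoro-5-[(2R)-2-hydroxy-2-[(2R)-2-methyloxiran-2-yl]ethyl]phenyl}ethan-1-one | CC(=O)c1cc(C[C@@H](O)[C@@]2(C)CO2)c(F)cc1O[Si](C)(C)C(C)(C)C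
F4 | step 6 | (2E)-3-(2,2-dimethyl-3,4-dihydro-2H-chromen-6-yl)-1-[(2S)-6-hydroxy-2-(2-hydroxypropan-2-yl)-2,3-dihydro-1-benzofuran-5-yl]prop-2-en-1-one | CC1(C)CCc2cc(/C=C/C(=O)c3cc4c(cc3O)O[C@H](C(C)(C)O)C4)ccc2O1
F5 | step 6 | (2E)-1-[(2S)-6-[(tert-butyldimethylsilyl)oxy]-2-(2-hydroxypropan-2-yl)-2,3-dihydro-1-benzofuran-5-yl]-3-(2,2-dimethyl-3,4-dihydro-2H-chromen-6-yl)prop-2-en-1-one | CC1(C)CCc2cc(/C=C/C(=O)c3cc4c(cc3O[Si](C)(C)C(C)(C)C)O[C@H](C(C)(C)O)C4)ccc2O1
F6 | step 6 | (3S)-1-[(2S)-6-[(tert-butyldimethylsilyl)oxy]-2-(2-hydroxypropan-2-yl)-2,3-dihydro-1-benzofuran-5-yl]-3-(2,2-dimethyl-3,4-dihydro-2H-chromen-6-yl)-3-(4,4,5,5-tetramethyl-1,3,2-dioxaborolan-2-yl)propan-1-one | CC1(C)CCc2cc([C@@H](B3OC(C)(C)C(C)(C)O3)CC(=O)c3cc4c(cc3O[Si](C)(C)C(C)(C)C)O[C@H](C(C)(C)O)C4)ccc2O1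
F7 | step 6 | (3S)-1-[(2S)-6-[(tert-butyldimethylsilyl)oxy]-2-(2-hydroxypropan-2-yl)-2,3-dihydro-1-benzofuran-5-yl]-3-(2,2-dimethyl-3,4-dihydro-2H-chromen-6-yl)-3-hydroxypropan-1-one | CC1(C)CCc2cc([C@@H](O)CC(=O)c3cc4c(cc3O[Si](C)(C)C(C)(C)C)O[C@H](C(C)(C)O)C4)ccc2O1
F8 | step 1 | 1-(5-bromo-4-fluoro-2-hydroxyphenyl)ethan-1-one | CC(=O)c1cc(Br)c(F)cc1O
F9 | step 1 | 1-{5-bromo-2-[(tert-butyldimethylsilyl)oxy]-4-fluorophenyl}ethan-1-one | CC(=O)c1cc(Br)c(F)cc1O[Si](C)(C)C(C)(C)C
F10 | step 1 | 1-{2-[(tert-butyldimethylsilyl)oxy]-4-fluoro-5-(hydroxymethyl)phenyl}ethan-1-one | CC(=O)c1cc(CO)c(F)cc1O[Si](C)(C)C(C)(C)C
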